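**Plan**

- Locants: ring C5–C10 (side chain on C5, acyloxy on C6, lactone arm C11/C12 on C7, lactone oxygen on C8, methyl on C10), exocyclic methylene C13, side chain C4→C1. Cuts, last-made first: C11=C13; the C6–O ester bond; C10–CH3 together with a 1,3-shift of oxygen from C6 back to C10; the C1–O ester bond; the lactone O–C8 bond; the C4–H bond (alkene hydrogenation); the C5–C4 bond (arene acylation).
- Enabling feature: C5–C10 plus the C11/C12 arm on C7 form a 4-methoxyphenylacetic acid whose methoxy carbon is C10. Birch reduction and hydrolysis turn C10 into a ketone with C7=C8 in the β,γ-position, so C8 becomes the β-carbon of an enone, five atoms from the carboxyl oxygen.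
- Forward: the six-membered ring is the arene of 1; the side chain is attached by Friedel–Crafts acylation and shaped by methylenation and hydrogenation; dearomatisation follows; the lactone ring closes in the key step; enone formation, methyl addition, oxidative transposition, reduction, inversion and α-methylenation finish the route.
- Stereochemistry: C4 from iridium-catalysed hydrogenation on the flat arene; C7 from the chiral diamine in the γ-protonation; C8 from the obligatory cis ring closure; C6 from convex-face Luche reduction followed by Mitsunobu inversion. C5 is left as an epimer mixture because it later becomes sp2.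
- No protecting group is used: the side-chain hydroxyl passes free through the Birch reduction and the key step and is then converted directly into the C1 isobutyrate of the target.

Key step: step 6

Assumption: the sense of induction in steps 3 and 6 is taken as drawn; if either runs the other way, the (R)-configured phosphinooxazoline ligand or the quinidine-derived pseudo-enantiomer of the diamine is used instead, with no other change.

**Step 1**
Reactants: 1 methyl 2-(4-methoxyphenyl)acetate; 2 4-chlorobutanoyl chloride
Product: 3 methyl 2-[3-(4-chlorobutanoyl)-4-methoxyphenyl]acetate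
Conditions: AlCl3 (2.5 equiv), CH2Cl2, 0 °C
Reagents that add atoms: none
Why: Friedel–Crafts acylation is directed ortho to the strongly donating methoxy group (its para position is occupied), so the C5–C4 bond should form at the only activated site, and the low temperature limits demethylation of the ortho-acyl anisole.

**Step 2**
Reactants: 3 methyl 2-[3-(4-chlorobutanoyl)-4-methoxyphenyl]acetate
Product: 4 methyl 2-[3-(5-chloropent-1-en-2-yl)-4-methoxyphenyl]acetate
Conditions: Zn, CH2Br2, TiCl4, THF/CH2Cl2, 0 °C → rt
Reagents that add atoms: dibromomethane, BrCBr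
Why: Takai–Lombardo methylenation uses a non-basic gem-dizinc/TiCl4 reagent that olefinates ketones in the presence of esters and alkyl chlorides, avoiding the enolisation (cyclopropane closure, arylacetate deprotonation) that a phosphorus ylide could cause.

**Step 3**
Reactants: 4 methyl 2-[3-(5-chloropent-1-en-2-yl)-4-methoxyphenyl]acetate
Product: 5 methyl 2-{3-[(2S)-5-chloropentan-2-yl]-4-methoxyphenyl}acetate
Conditions: H2 (1 bar), [Ir(cod)(L)][B(C6H3-3,5-(CF3)2)4] (1 mol %; cod = 1,5-cyclooctadiene, L = (4S)-4-tert-butyl-2-[2-(diphenylphosphanyl)phenyl]-4,5-dihydro-1,3-oxazole), CH2Cl2, rt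
Reagents that add atoms: none
Why: Iridium–phosphinooxazoline complexes effect asymmetric hydrogenation of unfunctionalised 2-aryl-1-alkenes, the P,N ligand differentiating the faces of the coordinated alkene so that hydrogen is delivered to C4 to give the (S) centre, with low pressure chosen because it favours selectivity for terminal alkenes.

**Step 4**
Reactants: 5 methyl 2-{3-[(2S)-5-chloropentan-2-yl]-4-methoxyphenyl}acetate
Product: 7 2-{3-[(2S)-5-hydroxypentan-2-yl]-4-methoxyphenyl}acetic acid, via acetate ester 6 (not isolated)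
Conditions: CsOAc, NaI (cat.), DMF, 80 °C; then LiOH, THF/MeOH/H2O, rt; HCl work-up
Reagents that add atoms: caesium acetate, CC(=O)[O-].[Cs+]; lithium hydroxide, [Li+].[OH-]
Why: Iodide-assisted SN2 displacement of the primary chloride by acetate followed by saponification of both esters replaces the C–Cl bond, which would not survive dissolving metal, by a hydroxyl and frees the carboxylic acid without touching the benzylic centre.

**Step 5**
Reactants: 7 2-{3-[(2S)-5-hydroxypentan-2-yl]-4-methoxyphenyl}acetic acid
Product: 9 2-{5-[(2S)-5-hydroxypentan-2-yl]-4-oxocyclohex-1-en-1-yl}acetic acid (both C5 epimers), via Birch diene 8 (not isolated)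
Conditions: Li, NH3 (l), THF, t-BuOH, −78 → −33 °C; NH4Cl; then (CO2H)2, MeOH/H2O, rt
Reagents that add atoms: water, O
Why: Birch reduction of the anisole (carboxylate and alkoxide being inert) leaves the methoxy- and alkyl-bearing carbons sp2 (C10=C5 and C7=C8), and mild oxalic acid hydrolysis of the enol ether then unveils the C10 ketone without moving C7=C8 into conjugation, C5 being protonated unselectively.

**Step 6**
Reactants: 9 2-{5-[(2S)-5-hydroxypentan-2-yl]-4-oxocyclohex-1-en-1-yl}acetic acid (both C5 epimers)
Product: 11 (3aR,7aR)-5-[(2S)-5-hydroxypentan-2-yl]tetrahydro-1-benzofuran-2,6(3H,7H)-dione (cis-fused keto lactone; both C5 epimers), via conjugated enone acid 10 (not isolated)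
Conditions: 9-amino-9-deoxy-epi-quinine (20 mol %, present as its salt with the substrate carboxylic acid), toluene, 0 °C → rt
Reagents that add atoms: none
Why: The primary amine condenses with the C10 ketone, loss of a C9 proton gives the linear dienamine N–C10=C9–C8=C7, and the protonated quinuclidine nitrogen returns the proton to the γ-carbon C7 on one face, giving the conjugated iminium ion of enone acid 10. The carboxylate then adds to C8 of this iminium-activated enone, and hydrolysis releases 11 and the catalyst. The closest known reaction type is the amine-catalysed enantioselective isomerisation of Birch-derived β,γ-unsaturated cyclohexenones coupled with oxa-Michael lactonisation. The lactone closes in a 5-exo-trig mode (O to C8, with C8=C9 outside the new ring), and the three-atom tether from C7 can reach C8 only on the same face, so the fusion must be cis. C7 (R) is set by the catalyst-controlled face of γ-protonation and C8 (R) follows from C7 through the ring constraint. The step needs γ- rather than α-protonation and catalyst rather than substrate control; the intramolecular proton shuttle of the diamine secures the first, the remote exocyclic C4 centre and the freely epimerising C5 centre exert little bias on the second, and lactone formation removes the enone so that C7 cannot racemise through the dienamine.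

**Step 7**
Reactants: 11 (3aR,7aR)-5-[(2S)-5-hydroxypentan-2-yl]tetrahydro-1-benzofuran-2,6(3H,7H)-dione
Product: 12 (4S)-4-[(3aR,7aR)-2,6-dioxooctahydro-1-benzofuran-5-yl]pentyl 2-methylpropanoate (both C5 epimers)
Conditions: (i-PrCO)2O, pyridine, 4-(dimethylamino)pyridine (cat.), CH2Cl2, 0 °C
Reagents that add atoms: 2-methylpropanoic anhydride, CC(C)C(=O)OC(=O)C(C)C
Why: Nucleophile-catalysed acylation of the only hydroxyl group installs the C1 isobutyrate of the target under conditions too mild to open the β-acyloxy ketone by retro-oxa-Michael reaction.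

**Step 8**
Reactants: 12 (4S)-4-[(3aR,7aR)-2,6-dioxooctahydro-1-benzofuran-5-yl]pentyl 2-methylpropanoate
Product: 13 (4S)-4-{(3aR,7aR)-2-oxo-6-[(trimethylsilyl)oxy]-2,3,3a,4,7,7a-hexahydro-1-benzofuran-5-yl}pentyl 2-methylpropanoate
Conditions: Me3SiCl, NaI, Et3N, MeCN, 0 °C → rt
Reagents that add atoms: chlorotrimethylsilane, C[Si](C)(C)Cl
Why: Iodotrimethylsilane formed in situ with a weak amine base enolises ketones reversibly and should give the thermodynamic, more substituted silyl enol ether (C10=C5), without a free enolate toward C9 that would expel the lactone oxygen.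

**Step 9**
Reactants: 13 (4S)-4-{(3aR,7aR)-2-oxo-6-[(trimethylsilyl)oxy]-2,3,3a,4,7,7a-hexahydro-1-benzofuran-5-yl}pentyl 2-methylpropanoate
Product: 14 (4S)-4-[(3aS,7aR)-2,6-dioxo-2,3,3a,6,7,7a-hexahydro-1-benzofuran-5-yl]pentyl 2-methylpropanoate
Conditions: Pd(OAc)2 (1.1 equiv), MeCN, rt
Reagents that add atoms: none
Why: In the Saegusa–Ito oxidation the silyl enol ether gives a palladium enolate at C5 whose β-hydride elimination into the ring (C6–H) should deliver the endocyclic C5=C6 enone under neutral conditions, erasing the C5 stereocentre.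

**Step 10**
Reactants: 14 (4S)-4-[(3aS,7aR)-2,6-dioxo-2,3,3a,6,7,7a-hexahydro-1-benzofuran-5-yl]pentyl 2-methylpropanoate
Product: 15 (4S)-4-[(3aS,7aR)-6-hydroxy-6-methyl-2-oxo-2,3,3a,6,7,7a-hexahydro-1-benzofuran-5-yl]pentyl 2-methylpropanoate (carbinol epimers at C10)
Conditions: CeCl3 (anhydrous), CH3MgBr, THF, −78 °C
Reagents that add atoms: methylmagnesium bromide, C[Mg]Br
Why: The weakly basic organocerium reagent adds 1,2 to the enone carbonyl at −78 °C faster than to the lactone or the isobutyrate and without γ-deprotonation, and the configuration of the new carbinol carbon is irrelevant because it becomes sp2 in the next step.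

**Step 11**
Reactants: 15 (4S)-4-[(3aS,7aR)-6-hydroxy-6-methyl-2-oxo-2,3,3a,6,7,7a-hexahydro-1-benzofuran-5-yl]pentyl 2-methylpropanoate
Product: 16 (4S)-4-[(3aR,7aR)-6-methyl-2,4-dioxo-2,3,3a,4,7,7a-hexahydro-1-benzofuran-5-yl]pentyl 2-methylpropanoate
Conditions: [C5H5NH][CrO3Cl] (pyridinium chlorochromate, 3 equiv), SiO2, CH2Cl2, 0 °C → rt; short silica filtration, used at once
Reagents that add atoms: pyridinium chlorochromate, [O-][Cr](=O)(=O)Cl.c1cc[nH+]cc1
Why: In the Babler–Dauben oxidative transposition the tertiary chromate ester undergoes a [3,3]-shift to the secondary C6 chromate, which is oxidised to the ketone, so oxygen moves to C6 and the double bond to C5=C10.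

**Step 12**
Reactants: 16 (4S)-4-[(3aR,7aR)-6-methyl-2,4-dioxo-2,3,3a,4,7,7a-hexahydro-1-benzofuran-5-yl]pentyl 2-methylpropanoate
Product: 17 (4S)-4-[(3aS,4R,7aR)-4-hydroxy-6-methyl-2-oxo-2,3,3a,4,7,7a-hexahydro-1-benzofuran-5-yl]pentyl 2-methylpropanoate (C6 hydroxyl cis to the C7–C11 bond)
Conditions: NaBH4, CeCl3·7H2O, MeOH, −78 °C; AcOH quench at −78 °C
Reagents that add atoms: none
Why: Luche reduction gives 1,2-reduction of the enone, with hydride arriving on the convex face opposite the cis-fused lactone, so the C6 hydroxyl should be cis to C7–C11, which is the epimer of the target configuration.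

**Step 13**
Reactants: 17 (4S)-4-[(3aS,4R,7aR)-4-hydroxy-6-methyl-2-oxo-2,3,3a,4,7,7a-hexahydro-1-benzofuran-5-yl]pentyl 2-methylpropanoate
Product: 18 (4S)-4-{(3aR,4S,7aR)-6-methyl-4-[(2-methylpropanoyl)oxy]-2-oxo-2,3,3a,4,7,7a-hexahydro-1-benzofuran-5-yl}pentyl 2-methylpropanoate
Conditions: PPh3, diisopropyl azodicarboxylate, i-PrCO2H, toluene, 0 °C → rt
Reagents that add atoms: 2-methylpropanoic acid, CC(C)C(=O)O
Why: In the Mitsunobu esterification isobutyrate displaces the oxyphosphonium group by SN2 attack from the open convex face, inverting C6 to the (S) ester trans to C7–C11 as in the target.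

**Step 14**
Reactants: 18 (4S)-4-{(3aR,4S,7aR)-6-methyl-4-[(2-methylpropanoyl)oxy]-2-oxo-2,3,3a,4,7,7a-hexahydro-1-benzofuran-5-yl}pentyl 2-methylpropanoate
Product: 21 (4S)-4-{(3aR,4S,7aR)-6-methyl-3-methylidene-4-[(2-methylpropanoyl)oxy]-2-oxo-2,3,3a,4,7,7a-hexahydro-1-benzofuran-5-yl}pentyl 2-methylpropanoate (CNP0509808.1), via Mannich base 19 (not isolated), via ammonium iodide 20 (not isolated)
Conditions: LiN(i-Pr)2 (1.1 equiv), THF, −78 °C; CH2=NMe2+ I−, −78 → 0 °C; then CH3I, MeOH, rt; then aq. NaHCO3, EtOAc, rt
Reagents that add atoms: N,N-dimethylmethylideneammonium iodide (Eschenmoser's salt), C=[N+](C)C.[I-]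
Why: The lactone α-CH2 (C11) is the most acidic C–H (the isobutyrate α-carbons are tertiary and less acidic), so kinetic enolisation, Mannich reaction, quaternisation and E1cB loss of trimethylamine should give the α-methylene lactone without touching the existing stereocentres.

**Compound list**

1 | methyl 2-(4-methoxyphenyl)acetate | COC(=O)Cc1ccc(OC)cc1 | starting material
2 | 4-chlorobutanoyl chloride | O=C(Cl)CCCCl | starting material
3 | methyl 2-[3-(4-chlorobutanoyl)-4-methoxyphenyl]acetate | COC(=O)Cc1ccc(OC)c(c1)C(=O)CCCCl | intermediate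
4 | methyl 2-[3-(5-chloropent-1-en-2-yl)-4-methoxyphenyl]acetate | COC(=O)Cc1ccc(OC)c(c1)C(=C)CCCCl | intermediate
5 | methyl 2-{3-[(2S)-5-chloropentan-2-yl]-4-methoxyphenyl}acetate | COC(=O)Cc1ccc(OC)c(c1)[C@@H](C)CCCCl | intermediate
6 | methyl 2-{3-[(2S)-5-acetoxypentan-2-yl]-4-methoxyphenyl}acetate (not isolated) | COC(=O)Cc1ccc(OC)c(c1)[C@@H](C)CCCOC(C)=O | intermediate
7 | 2-{3-[(2S)-5-hydroxypentan-2-yl]-4-methoxyphenyl}acetic acid | OC(=O)Cc1ccc(OC)c(c1)[C@@H](C)CCCO | intermediate
8 | 2-{5-[(2S)-5-hydroxypentan-2-yl]-4-methoxycyclohexa-1,4-dien-1-yl}acetic acid (not isolated) | COC1=C([C@@H](C)CCCO)CC(CC(=O)O)=CC1 | intermediate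
9 | 2-{5-[(2S)-5-hydroxypentan-2-yl]-4-oxocyclohex-1-en-1-yl}acetic acid (C5 epimers) | O=C1CC=C(CC(=O)O)CC1[C@@H](C)CCCO | intermediate
10 | 2-{(1R)-5-[(2S)-5-hydroxypentan-2-yl]-4-oxocyclohex-2-en-1-yl}acetic acid (not isolated; C5 epimers) | O=C1C=C[C@@H](CC(=O)O)CC1[C@@H](C)CCCO | intermediate
11 | (3aR,7aR)-5-[(2S)-5-hydroxypentan-2-yl]tetrahydro-1-benzofuran-2,6(3H,7H)-dione (C5 epimers) | C1C(=O)O[C@@H]2CC(=O)C([C@@H](C)CCCO)C[C@H]12 | intermediate
12 | (4S)-4-[(3aR,7aR)-2,6-dioxooctahydro-1-benzofuran-5-yl]pentyl 2-methylpropanoate (C5 epimers) | C1C(=O)O[C@@H]2CC(=O)C([C@@H](C)CCCOC(=O)C(C)C)C[C@H]12 | intermediate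
13 | (4S)-4-{(3aR,7aR)-2-oxo-6-[(trimethylsilyl)oxy]-2,3,3a,4,7,7a-hexahydro-1-benzofuran-5-yl}pentyl 2-methylpropanoate | C1C(=O)O[C@@H]2CC(O[Si](C)(C)C)=C([C@@H](C)CCCOC(=O)C(C)C)C[C@H]12 | intermediate
14 | (4S)-4-[(3aS,7aR)-2,6-dioxo-2,3,3a,6,7,7a-hexahydro-1-benzofuran-5-yl]pentyl 2-methylpropanoate | C1C(=O)O[C@@H]2CC(=O)C([C@@H](C)CCCOC(=O)C(C)C)=C[C@H]12 | intermediate
15 | (4S)-4-[(3aS,7aR)-6-hydroxy-6-methyl-2-oxo-2,3,3a,6,7,7a-hexahydro-1-benzofuran-5-yl]pentyl 2-methylpropanoate (carbinol epimers) | C1C(=O)O[C@@H]2CC(C)(O)C([C@@H](C)CCCOC(=O)C(C)C)=C[C@H]12 | intermediate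
16 | (4S)-4-[(3aR,7aR)-6-methyl-2,4-dioxo-2,3,3a,4,7,7a-hexahydro-1-benzofuran-5-yl]pentyl 2-methylpropanoate | C1C(=O)O[C@@H]2CC(C)=C([C@@H](C)CCCOC(=O)C(C)C)C(=O)[C@H]12 | intermediate
17 | (4S)-4-[(3aS,4R,7aR)-4-hydroxy-6-methyl-2-oxo-2,3,3a,4,7,7a-hexahydro-1-benzofuran-5-yl]pentyl 2-methylpropanoate | C1C(=O)O[C@@H]2CC(C)=C([C@@H](C)CCCOC(=O)C(C)C)[C@H](O)[C@H]12 | intermediate
18 | (4S)-4-{(3aR,4S,7aR)-6-methyl-4-[(2-methylpropanoyl)oxy]-2-oxo-2,3,3a,4,7,7a-hexahydro-1-benzofuran-5-yl}pentyl 2-methylpropanoate | C1C(=O)O[C@@H]2CC(C)=C([C@@H](C)CCCOC(=O)C(C)C)[C@@H](OC(=O)C(C)C)[C@H]12 | intermediate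
19 | 3-[(dimethylamino)methyl] derivative of 18 (Mannich base at C11, either configuration; not isolated) | CN(C)CC1C(=O)O[C@@H]2CC(C)=C([C@@H](C)CCCOC(=O)C(C)C)[C@@H](OC(=O)C(C)C)[C@H]12 | intermediate
20 | trimethylammonium iodide of 19 (not isolated) | C[N+](C)(C)CC1C(=O)O[C@@H]2CC(C)=C([C@@H](C)CCCOC(=O)C(C)C)[C@@H](OC(=O)C(C)C)[C@H]12.[I-] | intermediate
21 | (4S)-4-{(3aR,4S,7aR)-6-methyl-3-methylidene-4-[(2-methylpropanoyl)oxy]-2-oxo-2,3,3a,4,7,7a-hexahydro-1-benzofuran-5-yl}pentyl 2-methylpropanoate | C=C1C(=O)O[C@@H]2CC(C)=C([C@@H](C)CCCOC(=O)C(C)C)[C@@H](OC(=O)C(C)C)[C@H]12 | target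

**Step count and risks**

Total steps: 14. Longest linear sequence: 14 steps, from 1.

Steps most likely to fail:

1. Step 8. Enolisation and silylation may run toward C9 instead of C5, and the C9 enol derivative can expel the lactone oxygen, so the wrong or a ring-opened silyl enol ether would enter the oxidation. The fallback sets out from 12 and avoids any enol derivative. Addition of CH3MgBr/CeCl3 (THF, −78 °C) to the saturated ketone should give the tertiary alcohol (4S)-4-[(3aR,7aR)-6-hydroxy-6-methyl-2-oxooctahydro-1-benzofuran-5-yl]pentyl 2-methylpropanoate F1. Dehydration with the Burgess reagent (toluene, 50 °C), which takes tertiary alcohols mainly to the most substituted olefin, should give the C5=C10 alkene (4S)-4-[(3aR,7aR)-6-methyl-2-oxo-2,3,3a,4,7,7a-hexahydro-1-benzofuran-5-yl]pentyl 2-methylpropanoate F2. Allylic oxidation with CrO3·3,5-dimethylpyrazole (CH2Cl2, −20 °C) is expected at C6, because C9 is deactivated by the neighbouring lactone oxygen, and returns the route at 16, replacing steps 8 to 11.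

2. Step 11. Under the acidic hexavalent chromium conditions the tertiary allylic alcohol may ionise and dehydrate, and enone 16 may lose the lactone oxygen by β-elimination and tautomerise to a phenol. The fallback sets out from 15 and never forms the ketone. A catalytic rhenium oxo complex, Ph3SiOReO3 (Et2O, −50 → 0 °C), effects a redox-neutral, suprafacial 1,3-transposition of the allylic hydroxyl, driven by formation of the tetrasubstituted C5=C10 olefin. From the carbinol epimer expected from convex-face addition in step 10, the hydroxyl arrives at C6 on the lactone face, which is 17, where the route is rejoined (steps 11 and 12 replaced).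

3. Step 13. The hindered allylic oxyphosphonium ion may ionise rather than undergo SN2 displacement, leading to elimination to a diene or loss of configurational control at C6. The fallback sets out from 16 and needs no inversion. Corey–Bakshi–Shibata reduction with the (R)-2-methyl-oxazaborolidine and catecholborane (toluene, −78 °C), the catalyst enantiomer predicted to override the substrate bias if the alkenyl flank acts as the large group, should give the trans allylic alcohol (4S)-4-[(3aS,4S,7aR)-4-hydroxy-6-methyl-2-oxo-2,3,3a,4,7,7a-hexahydro-1-benzofuran-5-yl]pentyl 2-methylpropanoate F3. Acylation with 2-methylpropanoic anhydride, pyridine and catalytic 4-(dimethylamino)pyridine, with retention, returns the route at 18 (steps 12 and 13 replaced).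

**Further compounds**

F1 | step 8 | (4S)-4-[(3aR,7aR)-6-hydroxy-6-methyl-2-oxooctahydro-1-benzofuran-5-yl]pentyl 2-methylpropanoate (epimers at C5 and C10) | C1C(=O)O[C@@H]2CC(C)(O)C([C@@H](C)CCCOC(=O)C(C)C)C[C@H]12
F2 | step 8 | (4S)-4-[(3aR,7aR)-6-methyl-2-oxo-2,3,3a,4,7,7a-hexahydro-1-benzofuran-5-yl]pentyl 2-methylpropanoate | C1C(=O)O[C@@H]2CC(C)=C([C@@H](C)CCCOC(=O)C(C)C)C[C@H]12
F0 | step 11 | none | none
F3 | step 13 | (4S)-4-[(3aS,4S,7aR)-4-hydroxy-6-methyl-2-oxo-2,3,3a,4,7,7a-hexahydro-1-benzofuran-5-yl]pentyl 2-methylpropanoate | C1C(=O)O[C@@H]2CC(C)=C([C@@H](C)CCCOC(=O)C(C)C)[C@@H](O)[C@H]12
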